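**Structural features**

The target is an 8-O-4' neolignan of the arylglycerol β-aryl ether type: a three-carbon chain C7–C8–C9 whose only rings are two benzene rings. Ring A (4-hydroxy-3,5-dimethoxyphenyl) is bonded through carbon to C7. Ring B (4-allyl-2,6-dimethoxyphenyl) is bonded through its phenolic oxygen to C8, and C9 is a primary alcohol. The two stereocentres are neighbours: C7 (R) is a secondary benzylic carbinol and C8 (S) is the ether carbon. Their relation is erythro, which in the zigzag drawing of ring A–C7–C8–C9 places the C7 hydroxyl and the C8 aryloxy group on opposite sides (anti). Fragile points are: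
- the terminal allyl group (migration into conjugation, hydroboration, hydrogenation);
- the benzylic C7–O bond para to the ring A oxygen (ionisation under acid would scramble C7);
- the free electron-rich phenol;
- in any precursor with a carbonyl group at C9, the acidic C8–H and the retro-aldol pathway across C7–C8.

The real difficulty is acyclic control of both relative and absolute configuration on a bond with no ring to bias it, together with a 2,6-disubstituted aryloxy group that is awkward to introduce late at a secondary carbon. The key step exploits the aldol pattern: C8 lies between C9, which can be held at the carboxyl level, and the carbinol carbon C7 on ring A. C7–C8 can therefore be made from an enolate that already carries the ring B oxygen at C8 and the aldehyde of ring A, with a removable controller on C9.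

**Logic of the disconnections**

11 ⇒ 10. Only the O–Si bond on the ring A phenol oxygen is involved. The phenol is kept masked to the end because a free phenoxide para to C7 would favour retro-aldol cleavage and quinone methide chemistry in the earlier basic steps. Nothing is gained in skeleton; the demand is an unmasking that is neither acidic (C7 ionisation) nor strongly basic (allyl migration).

10 ⇒ 9. C9 is taken back from the alcohol to the acyl level and bonded to the nitrogen of the chiral auxiliary. This makes C8 enolisable and installs the stereocontroller, so the chain acquires an aldol retron. The forward reduction must attack the exocyclic carbonyl only, leave the terminal alkene and the aryl silyl ether alone, and be faster than retro-aldol cleavage or deprotonation at C8.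

9 ⇒ 5 + 7 (through 8). The C7–C8 bond is cut. It is the only C–C bond flanked by both stereocentres, so the cut removes both at once and divides the molecule into two halves of similar size, each with one ring. The forward step must give the anti pair, use one enolate face, and be made irreversible by trapping the aldolate as 8.

5 ⇒ 2 + 3 (through 4). The N–acyl bond is cut, separating the commercial auxiliary from an achiral acid. The acylation must proceed without a base strong enough to disturb the allyl arene.

2 ⇒ 1. The O–CH2 bond is cut, not the O–aryl bond. Making the hindered aryl ether at a primary carbon, before any stereocentre exists, avoids a later substitution by a 2,6-disubstituted phenoxide at a secondary carbon. The only demand is a simple SN2 reaction with a two-carbon α-halo acid.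

7 ⇒ 6. The O–Si bond is cut. The silyl group removes the acidic proton that would quench the enolate and bind the magnesium salt in the aldol step, and it must survive amine base, chloride and a brief acidic work-up.

**Other disconnections considered**

Alternative 1: The cut is the ether bond between the C8 oxygen and C4 of ring B. In the forward step the sodium alkoxide of the cyclic silylene A1, whose C7 and C9 oxygens are tied together so that only the C8 hydroxyl is free, would attack the fluoroarene A2 by addition–elimination to give the aryl ether A3. The formyl group of A3 would then have to be converted into the allyl group.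
- In its favour: both stereocentres exist before the coupling and no bond at a stereocentre is broken, so the key step needs no stereoselection. On this point it is better than the chosen plan. It is equally convergent.
- Against it: the fluorine-bearing carbon of A2 sits between two methoxy groups and is activated only by one para formyl group, so a hindered secondary alkoxide should add slowly. That alkoxide is next to two silicon-bound oxygens and can trigger silyl migration, which would move the free oxygen to C7 or C9. It can also add to the formyl group or reduce it by hydride transfer.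
- Further cost: turning the formyl group of A3 into an allyl group takes about three steps beside a benzylic C7–O bond. A1 itself needs an erythro triol with three differentiated oxygens, whereas asymmetric dihydroxylation of an E-alkene delivers the threo relation and would need an inversion.
- Comparison: structurally it makes the hindered aryl ether last, where the chosen plan makes it first at a primary carbon. Mechanistically it swaps a stereo-defining C–C bond formation for a stereo-neutral C–O bond formation. In step economy it is clearly inferior, at roughly twice the step count.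

Alternative 2: The cut is the bond between C7 and C1 of ring A. In the forward step the aryllithium A6, made from the bromide A5 by bromine–lithium exchange, would add to the α-aryloxy aldehyde A4 to give the bis-silyl ether A7.
- In its favour: it is convergent and forms the same number of skeletal bonds as the chosen step (equal). C8 arrives with its configuration in place. The polar Felkin–Anh model (aryloxy group antiperiplanar to the nucleophile, attack past hydrogen) predicts the erythro isomer, and the hindered, weakly basic aryl ether oxygen is a poor ligand for chelation. A7 is one fluoride treatment from the target, a shorter end-game than the chosen plan (better on this point). No auxiliary has to be removed.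
- Against it: only C7 is made, by 1,2-induction with a very reactive nucleophile, so modest selectivity is to be expected. Any lithium chelation by the ether oxygens would favour the threo isomer. A4 has an acidic hydrogen between a formyl and an aryloxy group and may enolise, which would erode C8 and quench A6.
- Further cost: making A4 as a single enantiomer needs the hindered aryl ether to be formed at a secondary carbon with inversion, plus redox and protecting-group adjustments, about four to five steps. The total would be about eight or nine steps.
- Comparison: same bond count, but one new stereocentre instead of two, substrate control instead of auxiliary control, and a longer, stereochemically less certain route.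

Alternative 3: The retron is the C7–H bond; no skeletal bond is formed. The β-hydroxy ester A9 is traced back to the racemic β-keto ester A8. In the forward step a chiral divalent ruthenium hydride would reduce one enantiomer of A8 faster while the acidic C8–H lets the enantiomers interconvert through the enol (dynamic kinetic resolution by asymmetric transfer hydrogenation).
- In its favour: chirality is used catalytically, both centres come from a racemate, and no auxiliary is attached or removed. This is better than the chosen plan on reagent economy. A9 has the same functional pattern as 9 and would need the same two closing operations, so the end-game is equal.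
- Against it: the step builds no skeleton, so A8 must first be assembled by C-acylation and by etherification with the hindered phenol 1, about three to four steps. No simple model secures the anti (erythro) over the syn (threo) isomer for an aryloxy substituent at C8, and the syn relation is at least as likely. The ketone is deactivated by the para oxygen of ring A.
- Chemoselectivity: ruthenium hydrides also catalyse migration of a terminal allyl double bond into conjugation, and hydrogen gas in place of transfer conditions would saturate it.
- Comparison: similar length or one to two steps longer, catalyst control instead of auxiliary control, but two open selectivity questions (diastereosense and the alkene) where the chosen plan has one.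

Key step: step 4

Remark on the chemistry (assumption): the reacting face of the chelated magnesium enolate of 5 is taken to be the one that the auxiliary leaves open in alkylations of chelated imide enolates. On that basis the (S)-auxiliary leads to (2R,3R)-9. C8 is R in 9 and S in 10 and 11 without any change of geometry, because reduction of C9 exchanges the CIP ranks of C9 and C7; erythro and anti (zigzag) describe the same relation for this chain.

**Step 1**
Reactants: 1 4-allyl-2,6-dimethoxyphenol
Product: 2 (4-allyl-2,6-dimethoxyphenoxy)acetic acid
Conditions: NaH (2.5 equiv), BrCH2CO2H (1.2 equiv), THF, 0 °C to reflux; then 1 M HCl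
Reagents that add atoms: bromoacetic acid, OC(=O)CBr
Why: Williamson ether synthesis: the sodium phenoxide of 1 displaces bromide from sodium bromoacetate at an unhindered primary carbon (SN2), which a 2,6-dimethoxyphenoxide should manage easily; NaH in THF is not able to move the allyl double bond into conjugation.

**Step 2**
Reactants: 2 (4-allyl-2,6-dimethoxyphenoxy)acetic acid; 3 (S)-4-benzyloxazolidin-2-one
Product: 5 (S)-4-benzyl-3-[(4-allyl-2,6-dimethoxyphenoxy)acetyl]oxazolidin-2-one, via mixed pivalic anhydride 4 (not isolated)
Conditions: PivCl, Et3N, THF, −20 °C; then LiCl, 3, −20 °C to rt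
Reagents that add atoms: pivaloyl chloride, CC(C)(C)C(=O)Cl (its acyl group is carried by 4 only)
Why: N-acylation of an oxazolidinone through a mixed anhydride: the oxazolidinone, activated by LiCl/Et3N, should attack 4 at the less hindered and more electrophilic aryloxyacetyl carbonyl, so no organolithium base meets the allyl arene; the auxiliary stereocentre is not involved.

**Step 3**
Reactants: 6 syringaldehyde (4-hydroxy-3,5-dimethoxybenzaldehyde)
Product: 7 4-(tert-butyldimethylsilyloxy)-3,5-dimethoxybenzaldehyde
Conditions: TBSCl (1.2 equiv), imidazole (2.5 equiv), DMF, rt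
Reagents that add atoms: tert-butyldimethylsilyl chloride, CC(C)(C)[Si](C)(C)Cl
Why: Imidazole-mediated silylation of a phenol; the acidic phenol para to the formyl group should silylate readily despite its two methoxy neighbours, and the silyl ether removes the proton that would otherwise quench the enolate and bind MgCl2 in step 4.

**Step 4**
Reactants: 5 (S)-4-benzyl-3-[(4-allyl-2,6-dimethoxyphenoxy)acetyl]oxazolidin-2-one; 7 4-(tert-butyldimethylsilyloxy)-3,5-dimethoxybenzaldehyde
Product: 9 (S)-4-benzyl-3-[(2R,3R)-2-(4-allyl-2,6-dimethoxyphenoxy)-3-[4-(tert-butyldimethylsilyloxy)-3,5-dimethoxyphenyl]-3-hydroxypropanoyl]oxazolidin-2-one, via O-trimethylsilyl anti-aldol adduct 8 (not isolated)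
Conditions: 7 (1.3 equiv), MgCl2 (0.2 equiv), Et3N (2 equiv), Me3SiCl (1.5 equiv), EtOAc, 23 °C; then 1 M HCl, THF, 0 °C
Reagents that add atoms: chlorotrimethylsilane, C[Si](C)(C)Cl (its silyl group is carried by 8 only)
Why: Magnesium-halide-catalysed direct anti-aldol addition of an N-acyloxazolidinone by soft enolisation: MgCl2 binds both imide carbonyls of 5, and Et3N then removes the acidified C8 proton to give the Z-enolate (aryloxy group cis to the enolate oxygen), which stays chelated to the ring carbonyl. Aldehyde 7 binds to the same divalent magnesium centre and the C7–C8 bond forms within a closed, boat-like array; Me3SiCl silylates the magnesium aldolate to 8, which releases MgCl2 for the next turnover and makes the addition irreversible, and dilute acid at work-up cleaves only the alkyl trimethylsilyl ether. No ring is closed. C8 is controlled by the benzyl group at C4 of the (S)-auxiliary, which covers one face of the planar chelated enolate so that the aldehyde adds to the other. C7 is controlled by the boat-like arrangement, in which the aryl group of 7 points away from the auxiliary and the aryloxy group, so the aldehyde face that gives the anti (erythro) pair is used. The step needs chemoselective enolisation, anti simple selectivity and high facial selectivity: the first is secured by two-point binding of the imide and the inductive effect of the aryloxy group (7 has no α-hydrogen, and the aryl silyl ether and allyl group are inert to Et3N and Me3SiCl), the other two by the rigid chelate. The closest known reaction type is the MgCl2/Et3N/Me3SiCl anti-aldol of N-propionyl oxazolidinones with non-enolisable aromatic aldehydes; a boron enolate would instead give the syn (threo) pair.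

**Step 5**
Reactants: 9 (S)-4-benzyl-3-[(2R,3R)-2-(4-allyl-2,6-dimethoxyphenoxy)-3-[4-(tert-butyldimethylsilyloxy)-3,5-dimethoxyphenyl]-3-hydroxypropanoyl]oxazolidin-2-one
Product: 10 (1R,2S)-2-(4-allyl-2,6-dimethoxyphenoxy)-1-[4-(tert-butyldimethylsilyloxy)-3,5-dimethoxyphenyl]propane-1,3-diol
Conditions: LiBH4 (2.5 equiv), MeOH (2.5 equiv), THF, 0 °C; aq. NH4Cl
Reagents that add atoms: none
Why: Reductive cleavage of an N-acyloxazolidinone with LiBH4: hydride should add to the exocyclic carbonyl, which is activated by the α-aryloxy group and reached intramolecularly from the C7 alkoxyborohydride, and the released aldehyde is reduced on to the C9 alcohol. Methanol converts the reagent into the more selective LiBH3(OMe) and intercepts borane, so the allyl group should not be hydroborated; at 0 °C reduction should outrun enolisation at C8, and neither stereocentre is touched.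

**Step 6**
Reactants: 10 (1R,2S)-2-(4-allyl-2,6-dimethoxyphenoxy)-1-[4-(tert-butyldimethylsilyloxy)-3,5-dimethoxyphenyl]propane-1,3-diol
Product: 11 (1R,2S)-2-(4-allyl-2,6-dimethoxyphenoxy)-1-(4-hydroxy-3,5-dimethoxyphenyl)propane-1,3-diol (erythro, 7R,8S; the target)
Conditions: Bu4NF (1.1 equiv), AcOH (1.1 equiv), THF, 0 °C
Reagents that add atoms: none
Why: Fluoride-induced cleavage of an aryl silyl ether, driven by the Si–F bond with the phenoxide as leaving group. The AcOH buffer keeps the liberated phenol protonated, so the medium is neither basic enough for quinone methide chemistry or allyl migration nor acidic enough to ionise the benzylic C7–O bond.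

**Compound list**

1 | 4-allyl-2,6-dimethoxyphenol | C=CCc1cc(OC)c(O)c(OC)c1 | starting material
2 | (4-allyl-2,6-dimethoxyphenoxy)acetic acid | C=CCc1cc(OC)c(OCC(=O)O)c(OC)c1 | intermediate
3 | (S)-4-benzyloxazolidin-2-one | O=C1OC[C@H](Cc2ccccc2)N1 | starting material
4 | (4-allyl-2,6-dimethoxyphenoxy)acetic pivalic anhydride (formed in the flask) | C=CCc1cc(OC)c(OCC(=O)OC(=O)C(C)(C)C)c(OC)c1 | intermediate
5 | (S)-4-benzyl-3-[(4-allyl-2,6-dimethoxyphenoxy)acetyl]oxazolidin-2-one | C=CCc1cc(OC)c(OCC(=O)N2[C@@H](Cc3ccccc3)COC2=O)c(OC)c1 | intermediate
6 | syringaldehyde | O=Cc1cc(OC)c(O)c(OC)c1 | starting material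
7 | 4-(tert-butyldimethylsilyloxy)-3,5-dimethoxybenzaldehyde | O=Cc1cc(OC)c(O[Si](C)(C)C(C)(C)C)c(OC)c1 | intermediate
8 | (S)-4-benzyl-3-[(2R,3R)-2-(4-allyl-2,6-dimethoxyphenoxy)-3-[4-(tert-butyldimethylsilyloxy)-3,5-dimethoxyphenyl]-3-(trimethylsilyloxy)propanoyl]oxazolidin-2-one (formed in the flask) | C=CCc1cc(OC)c(O[C@@H](C(=O)N2[C@@H](Cc3ccccc3)COC2=O)[C@H](O[Si](C)(C)C)c4cc(OC)c(O[Si](C)(C)C(C)(C)C)c(OC)c4)c(OC)c1 | intermediate
9 | (S)-4-benzyl-3-[(2R,3R)-2-(4-allyl-2,6-dimethoxyphenoxy)-3-[4-(tert-butyldimethylsilyloxy)-3,5-dimethoxyphenyl]-3-hydroxypropanoyl]oxazolidin-2-one | C=CCc1cc(OC)c(O[C@@H](C(=O)N2[C@@H](Cc3ccccc3)COC2=O)[C@H](O)c4cc(OC)c(O[Si](C)(C)C(C)(C)C)c(OC)c4)c(OC)c1 | intermediate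
10 | (1R,2S)-2-(4-allyl-2,6-dimethoxyphenoxy)-1-[4-(tert-butyldimethylsilyloxy)-3,5-dimethoxyphenyl]propane-1,3-diol | C=CCc1cc(OC)c(O[C@@H](CO)[C@H](O)c2cc(OC)c(O[Si](C)(C)C(C)(C)C)c(OC)c2)c(OC)c1 | intermediate
11 | (1R,2S)-2-(4-allyl-2,6-dimethoxyphenoxy)-1-(4-hydroxy-3,5-dimethoxyphenyl)propane-1,3-diol | C=CCc1cc(OC)c(O[C@@H](CO)[C@H](O)c2cc(OC)c(O)c(OC)c2)c(OC)c1 | target

**Step count and least certain steps**

Total step count: 6. Longest linear sequence: 5 steps (steps 1, 2, 4, 5, 6 from 1); step 3 is a one-step branch from 6.

Step 4 (key step). The most likely failure is slow or incomplete addition together with drift of the anti/syn ratio. Aldehyde 7 is deactivated by its para oxygen. Imide 5 offers the divalent magnesium centre three further ether oxygens (the aryloxy oxygen and its two methoxy neighbours), which may saturate the metal so that the aldehyde is no longer held in the closed array. If addition is reversible before silylation, the ratio then reflects equilibration and not the boat-like pathway. A higher MgCl2 loading or added NaSbF6 is the first adjustment.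

The fallback changes the stereochemical strategy, sets out from 2 and 7 and rejoins the route at 11:
- Acid 2 would be coupled, as in step 2, with (R)-4-benzyloxazolidin-2-one to give the enantiomeric imide F1.
- Its dibutylboron Z-enolate (Bu2BOTf, i-Pr2NEt, CH2Cl2, −78 °C) should add to 7 through the chair transition state of the boron syn-aldol reaction to give the syn adduct F2. In F2, C8 already has the configuration of 9 and C7 the opposite one.
- LiBH4/MeOH should give the threo diol F3.
- Selective silylation of the primary C9 hydroxyl (TBSCl, imidazole, CH2Cl2, 0 °C) should give the C9 silyl ether F4.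
- Mitsunobu reaction with 4-nitrobenzoic acid (PPh3, DIAD, toluene, 0 °C) should invert C7 and give the erythro 4-nitrobenzoate F5.
- K2CO3/MeOH should remove the ester and the phenolic silyl group to give the C9-silylated phenol F6, and Bu4NF then gives 11.

Step 5. The most likely failure is retro-aldol cleavage across C7–C8 or epimerisation at C8 under the basic hydride conditions, because the aryloxy-imide enolate is a stabilised leaving partner and 7 is a stabilised aldehyde. Hydride attack at the ring carbonyl of the auxiliary is a second possibility. The fallback removes the free C7 oxygen before reduction, sets out from 9 and rejoins at 11. Compound 9 would be silylated (Et3SiOTf, 2,6-lutidine, CH2Cl2, −78 °C) to the C7 triethylsilyl ether F7. LiBH4/MeOH should reduce it to the C7-silylated primary alcohol F8, with any silyl migration between the C7 and C9 oxygens being harmless. Excess Bu4NF/AcOH would then remove both silyl groups to give 11.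

Step 2. The most likely failure is acyl transfer at the wrong carbonyl of 4 (N-pivaloylation) or incomplete acylation, because the LiCl/Et3N-activated oxazolidinone is a weak nucleophile and the aryloxyacetyl unit is flanked by a bulky aryl group. The fallback forms the ether after the imide, sets out from 1 and 3, rejoins at 5 and replaces steps 1 and 2. Oxazolidinone 3 would be N-acylated (n-BuLi, THF, −78 °C; bromoacetyl bromide) to give the bromoacetyl imide F9, and phenol 1 would be alkylated with it (K2CO3, acetone, rt) by SN2 at the primary carbon to give 5.

**Further compounds**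

F1 | step 4 | (R)-4-benzyl-3-[(4-allyl-2,6-dimethoxyphenoxy)acetyl]oxazolidin-2-one | C=CCc1cc(OC)c(OCC(=O)N2[C@H](Cc3ccccc3)COC2=O)c(OC)c1
F2 | step 4 | (R)-4-benzyl-3-[(2R,3S)-2-(4-allyl-2,6-dimethoxyphenoxy)-3-[4-(tert-butyldimethylsilyloxy)-3,5-dimethoxyphenyl]-3-hydroxypropanoyl]oxazolidin-2-one (syn) | C=CCc1cc(OC)c(O[C@@H](C(=O)N2[C@H](Cc3ccccc3)COC2=O)[C@@H](O)c4cc(OC)c(O[Si](C)(C)C(C)(C)C)c(OC)c4)c(OC)c1
F3 | step 4 | (1S,2S)-2-(4-allyl-2,6-dimethoxyphenoxy)-1-[4-(tert-butyldimethylsilyloxy)-3,5-dimethoxyphenyl]propane-1,3-diol (threo) | C=CCc1cc(OC)c(O[C@@H](CO)[C@@H](O)c2cc(OC)c(O[Si](C)(C)C(C)(C)C)c(OC)c2)c(OC)c1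
F4 | step 4 | (1S,2S)-2-(4-allyl-2,6-dimethoxyphenoxy)-3-(tert-butyldimethylsilyloxy)-1-[4-(tert-butyldimethylsilyloxy)-3,5-dimethoxyphenyl]propan-1-ol | C=CCc1cc(OC)c(O[C@@H](CO[Si](C)(C)C(C)(C)C)[C@@H](O)c2cc(OC)c(O[Si](C)(C)C(C)(C)C)c(OC)c2)c(OC)c1
F5 | step 4 | (1R,2S)-2-(4-allyl-2,6-dimethoxyphenoxy)-3-(tert-butyldimethylsilyloxy)-1-[4-(tert-butyldimethylsilyloxy)-3,5-dimethoxyphenyl]propyl 4-nitrobenzoate | C=CCc1cc(OC)c(O[C@@H](CO[Si](C)(C)C(C)(C)C)[C@H](OC(=O)c2ccc(cc2)[N+](=O)[O-])c3cc(OC)c(O[Si](C)(C)C(C)(C)C)c(OC)c3)c(OC)c1
F6 | step 4 | 4-[(1R,2S)-2-(4-allyl-2,6-dimethoxyphenoxy)-3-(tert-butyldimethylsilyloxy)-1-hydroxypropyl]-2,6-dimethoxyphenol | C=CCc1cc(OC)c(O[C@@H](CO[Si](C)(C)C(C)(C)C)[C@H](O)c2cc(OC)c(O)c(OC)c2)c(OC)c1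
F7 | step 5 | (S)-4-benzyl-3-[(2R,3R)-2-(4-allyl-2,6-dimethoxyphenoxy)-3-[4-(tert-butyldimethylsilyloxy)-3,5-dimethoxyphenyl]-3-(triethylsilyloxy)propanoyl]oxazolidin-2-one | C=CCc1cc(OC)c(O[C@@H](C(=O)N2[C@@H](Cc3ccccc3)COC2=O)[C@H](O[Si](CC)(CC)CC)c4cc(OC)c(O[Si](C)(C)C(C)(C)C)c(OC)c4)c(OC)c1
F8 | step 5 | (2S,3R)-2-(4-allyl-2,6-dimethoxyphenoxy)-3-[4-(tert-butyldimethylsilyloxy)-3,5-dimethoxyphenyl]-3-(triethylsilyloxy)propan-1-ol | C=CCc1cc(OC)c(O[C@@H](CO)[C@H](O[Si](CC)(CC)CC)c2cc(OC)c(O[Si](C)(C)C(C)(C)C)c(OC)c2)c(OC)c1
F9 | step 2 | (S)-4-benzyl-3-(bromoacetyl)oxazolidin-2-one | O=C(CBr)N1[C@@H](Cc2ccccc2)COC1=O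
A1 | alternative 1 | (4R,5S)-2,2-di-tert-butyl-4-[4-(tert-butyldimethylsilyloxy)-3,5-dimethoxyphenyl]-1,3,2-dioxasilinan-5-ol | O[C@@H](CO[Si]1(C(C)(C)C)C(C)(C)C)[C@H](O1)c2cc(OC)c(O[Si](C)(C)C(C)(C)C)c(OC)c2
A2 | alternative 1 | 4-fluoro-3,5-dimethoxybenzaldehyde | O=Cc1cc(OC)c(F)c(OC)c1
A3 | alternative 1 | 4-{[(4R,5S)-2,2-di-tert-butyl-4-[4-(tert-butyldimethylsilyloxy)-3,5-dimethoxyphenyl]-1,3,2-dioxasilinan-5-yl]oxy}-3,5-dimethoxybenzaldehyde | O=Cc1cc(OC)c(O[C@@H](CO[Si]2(C(C)(C)C)C(C)(C)C)[C@H](O2)c3cc(OC)c(O[Si](C)(C)C(C)(C)C)c(OC)c3)c(OC)c1
A4 | alternative 2 | (S)-2-(4-allyl-2,6-dimethoxyphenoxy)-3-(tert-butyldimethylsilyloxy)propanal | C=CCc1cc(OC)c(O[C@@H](CO[Si](C)(C)C(C)(C)C)C=O)c(OC)c1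
A5 | alternative 2 | (4-bromo-2,6-dimethoxyphenoxy)triisopropylsilane | COc1cc(Br)cc(OC)c1O[Si](C(C)C)(C(C)C)C(C)C
A6 | alternative 2 | [3,5-dimethoxy-4-(triisopropylsilyloxy)phenyl]lithium | [Li]c1cc(OC)c(O[Si](C(C)C)(C(C)C)C(C)C)c(OC)c1
A7 | alternative 2 | (1R,2S)-2-(4-allyl-2,6-dimethoxyphenoxy)-3-(tert-butyldimethylsilyloxy)-1-[3,5-dimethoxy-4-(triisopropylsilyloxy)phenyl]propan-1-ol | C=CCc1cc(OC)c(O[C@@H](CO[Si](C)(C)C(C)(C)C)[C@H](O)c2cc(OC)c(O[Si](C(C)C)(C(C)C)C(C)C)c(OC)c2)c(OC)c1
A8 | alternative 3 | methyl 2-(4-allyl-2,6-dimethoxyphenoxy)-3-[4-(tert-butyldimethylsilyloxy)-3,5-dimethoxyphenyl]-3-oxopropanoate (racemic) | C=CCc1cc(OC)c(OC(C(=O)OC)C(=O)c2cc(OC)c(O[Si](C)(C)C(C)(C)C)c(OC)c2)c(OC)c1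
A9 | alternative 3 | methyl (2R,3R)-2-(4-allyl-2,6-dimethoxyphenoxy)-3-[4-(tert-butyldimethylsilyloxy)-3,5-dimethoxyphenyl]-3-hydroxypropanoate | C=CCc1cc(OC)c(O[C@@H](C(=O)OC)[C@H](O)c2cc(OC)c(O[Si](C)(C)C(C)(C)C)c(OC)c2)c(OC)c1
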